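## The problem

The target is a sesquilignan built on a γ-butyrolactone (lignan locants: O1, carbonyl C9, C8, C8', methylene C9') that carries a 4-hydroxy-3-methoxybenzyl group (C7, ring A) on C8 and, trans to it on C8', the carbinol carbon C7' of a second guaiacyl ring (ring B). The para oxygen of ring B is the ether oxygen on C8'' of a guaiacylglycerol unit (C7''–C9'', ring C), so three aryl units are joined through one lactone and one secondary alkyl aryl ether. The five stereocentres form two groups that cannot relay information to each other: C8, C8' and C7' (all R) are contiguous, whereas C7'' and C8'' (both S, the threo pair) lie beyond ring B, so each group must be fixed absolutely on its own and the two must be matched. Within the first group C8' can dictate C8, because a lactone enolate is alkylated anti to its β-substituent, but the anti relation of O7' to the C8'–C8 bond has to come from the event that joins C7' to C8'; within the second group the syn relation of O7'' and O8'' is an aldol dyad. The ether carbon C8'' is flanked by a benzylic carbinol and a hydroxymethyl group, so substitution at C8'' on a late lactone intermediate cannot be relied on. Rough treatment is excluded: both benzylic alcohols are para-oxygenated and ionise in acid or are hydrogenolysed, the C7' hydroxyl is γ to the lactone carbonyl and can translactonise under base, and the ring C phenol is para to C7''. The enabling feature is that O1, C9, C8, C8' and C9' are the five atoms of furan and that C7' with its oxygen is an aldehyde carbonyl placed on a furan β-carbon. A carbonyl–furan [2+2] photocycloaddition can thus form C7'–C8' and tie O7' to C9', leaving C9 as an enol ether carbon to be oxidised and C9' as an acetal carbon to be reduced.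

## Retrosynthesis

**Unmasking (27 from 26 from 25).** Only O–benzyl and O–Si bonds are cut. The three alcohols are carried as tert-butyldimethylsilyl (TBS) ethers and the two phenols as benzyl ethers, so that 25 gives triol 26 with buffered fluoride and 26 gives 27 by neutral hydrogenolysis. Removing silicon while the phenols are still benzylated avoids quinone methide chemistry at C7''. No acid or base touches the hydroxy lactone. The forward steps must spare the benzylic C–O bonds.

**C7–C8 bond (25 from 21 and 23).** Cutting the benzyl group from C8 leaves the β-substituted lactone 21 and benzylic bromide 23, made in one step from alcohol 22. This cut is preferred over one at C8–C8' because the existing C8' centre then sets C8 by simple anti alkylation. 21 has one stereocentre fewer in the lactone part and no ring A.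

**C9 oxidation level (21 from 20).** The lactone carbonyl is traced to the enol ether carbon of the silylated 2,3-dihydrofuran 20. Direct chromate oxidation of a cyclic enol ether to the lactone is asked of the forward step. O7' must already be silylated, because a free benzylic carbinol would be oxidised first.

**O7'–Si bond and stereochemical sorting (20 from 18 and 19).** Cutting the silyl ether leads to carbinol 18, which cannot be had alone: it arises together with 19, the isomer of opposite configuration at C7' and C8'. The two differ only in how the carbinol unit relates to the remote side-chain centres, so chromatography cannot be expected to part them. A chiral acyl-transfer catalyst that recognises only the carbinol centre is therefore asked to esterify 19, and the silyl triflate then caps the untouched 18 in the same flask. The sorting thus delivers a new, protected compound, and the separation is between a silyl ether and an ester.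

**C9'–H bond (18 and 19 from 16 and 17).** The C9' methylene is traced to the acetal carbon of the oxetane-fused dihydrofurans 16 and 17: hydride replaces the oxetane oxygen at C9' and releases O7' as the free carbinol. The reduction is placed before the oxidation at C9 because the strained acetal would not survive an oxidant or acid. The forward step must capture the oxocarbenium ion faster than it loses the C8' proton.

**C7'–C8' and C9'–O7' bonds (16 and 17 from 14 and 15).** Both bonds are cut at once, which opens the oxetane and returns furan 15 and aryl aldehyde 14. No other cut creates the C7'/C8' pair with its relative configuration from two components in a single step. Aldehyde 14 already carries the complete, protected glycerol ether on its para oxygen, so the hindered C8''–O bond never has to be formed on the lactone and ring B needs no protecting group. The price is that the cycloaddition cannot distinguish the two faces of furan, so half of 14 enters the unwanted series (17, 19).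

**Formyl group (14 from 12).** The formyl carbon is cut from ring B, leaving aryl bromide 12. Bromine is inert through the aldol chemistry that builds the side chain, whereas a free formyl group would compete as the electrophile. Halogen–lithium exchange and formylation are asked of the forward step.

**C7''–C8'' bond (12 from 11 from 10 from 6 and 7).** Silyl ether 12 comes from diol 11, and 11 from imide 10 by reductive removal of the auxiliary. Cutting C7''–C8'' in 10 gives the aryloxyacetyl imide 6 and commercial aldehyde 7. A syn-selective glycolate aldol sets both centres as the threo pair in one step, which is why this cut is preferred over substitution at C8'' or addition of an aryl metal to an α-aryloxy aldehyde.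

**Imide (6 from 3 and 4; 3 from 1 and 2).** The N–acyl bond is cut to acid 3 and oxazolidinone 4, and the aryl ether of 3 to phenol 1 and bromoacetic acid 2. All four are simple, and the ether here is primary and unhindered.

## Roads not taken

Alternative 1: The cut removes the C8–C8' and C8–C7' bonds of a cyclopropane fused to the lactone. In the forward direction the allylic diazomalonate A1 gives a copper carbene (CuOTf with a chiral bis(oxazoline) ligand) that adds across the E-alkene and closes the three- and five-membered rings of A2 together. The donor–acceptor cyclopropane would then be opened at C7' by an oxygen nucleophile, and the ester on C8 would serve for benzylation before decarboxylation.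
- Merits: the step is catalytic and intramolecular, and the absolute configuration at C8' comes from a ligand, so no material is lost statistically. In this respect it is better than the chosen plan.
- Weak points: opening at an electron-rich benzylic carbon drifts towards an ionised course that would scramble C7'. C8 becomes quaternary, and its final configuration rests on a decarboxylative protonation next to a base-sensitive C7' oxygen. The ring B oxygen is only masked, so the C8'' ether must still be made on the lactone.
- Against it the chosen plan sets a C7'–O bond that is never broken after it forms, a C7'/C8' relation fixed by the ring geometry of the cycloadduct, and a side chain already in place.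

Alternative 2: The cut is the O1–C9' bond, traced to the cyclobutanone A3. A catalytic asymmetric Baeyer–Villiger oxidation (chiral acid catalyst, peroxide) inserts oxygen next to one of the two ring methylene groups and delivers lactone A4.
- Merits: the lactone oxidation level is reached directly, without acetal reduction or enol ether oxidation, and C8' is set by a catalyst. A4 is the ring B benzyl ether analogue of 21, so the later steps would be the same. On these points the road is as good as or better than the chosen one.
- Weak points: C7' lies outside the four-membered ring and is untouched by the key step. It must be set beforehand, and its relation to C8' then depends on catalyst and substrate matching. A3 itself needs several steps (ketene cycloaddition, dehalogenation), and a peroxide meets electron-rich arenes.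
- Against it the chosen plan sets the formation of C7'–C8' and their relative configuration in one step from an aldehyde and furan, with no separate control of C7'.

Alternative 3: The cut removes C8'–C9' and O1–C9. In the forward direction the C8' enolate of γ-keto ester A5 adds to formaldehyde A6, and the new hydroxyl closes onto the ester to give the trans keto lactone A7.
- Merits: the C1 unit is the cheapest possible, all steps are ground-state and scalable, the trans relation is under thermodynamic control because C8' is epimerisable, and C8 can come from an asymmetric alkylation. In scalability and absolute control at C8 it is better than the chosen plan.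
- Weak points: C8' of A5 bears two protons, so a second hydroxymethylation and dehydration to an α-methylene ketone compete with lactonisation. C7' arrives as a ketone, and its reduction must deliver the 7'R carbinol by 1,2-induction from an epimerisable neighbour. The ring B oxygen is again only masked.
- Against it the chosen plan sets a C7' that is formed as a carbinol with the correct relative configuration, so no ketone reduction is needed.

Key step: step 7

Remarks on the chemistry:
- Ar* stands for the 3-methoxy-4-{[(1S,2S)-1-[4-(benzyloxy)-3-methoxyphenyl]-1,3-bis[(tert-butyldimethylsilyl)oxy]propan-2-yl]oxy}phenyl group; TBS is tert-butyldimethylsilyl.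
- Compounds 1, 2, 4, 7, 15 and 22 are taken as commercial.
- Steps 7 and 8 each give two isomers that differ only in the relation of the new stereocentres to the remote side-chain centres. They are assumed not to separate by chromatography and are taken on together until step 9.
- The (S)-enantiomer of benzotetramisole is assumed to acylate the (S)-configured aryl carbinol (the mirror of the known preference of the (R)-catalyst for (R)-1-arylalkanols). If the sense is reversed on this substrate, the antipodal catalyst is used.

## Route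

Step 1
Reactants: 1 4-bromo-2-methoxyphenol; 2 bromoacetic acid
Product: 3 (4-bromo-2-methoxyphenoxy)acetic acid
Conditions: NaOH, H2O, reflux; then HCl (aq)
Reagents that add atoms: none
Why: Williamson ether synthesis of an aryloxyacetic acid from a phenoxide and a haloacetate; the aryl bromide is inert.

Step 2
Reactants: 3 (4-bromo-2-methoxyphenoxy)acetic acid; 4 (R)-4-benzyloxazolidin-2-one
Product: 6 (R)-4-benzyl-3-[(4-bromo-2-methoxyphenoxy)acetyl]oxazolidin-2-one, via mixed pivalic anhydride 5 (not isolated)
Conditions: PivCl, Et3N, THF, −20 °C; then LiCl, 4, −20 °C to rt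
Reagents that add atoms: none
Why: N-acylation of the oxazolidinone through the mixed anhydride; attack occurs at the less hindered aryloxyacetyl carbonyl.

Step 3
Reactants: 6 (R)-4-benzyl-3-[(4-bromo-2-methoxyphenoxy)acetyl]oxazolidin-2-one; 7 4-(benzyloxy)-3-methoxybenzaldehyde
Product: 10 (R)-4-benzyl-3-[(2R,3S)-3-[4-(benzyloxy)-3-methoxyphenyl]-2-(4-bromo-2-methoxyphenoxy)-3-hydroxypropanoyl]oxazolidin-2-one, via dibutylboron Z-enolate 8 (not isolated), via dibutylboron aldolate 9 (not isolated)
Conditions: Bu2BOTf, Et3N, CH2Cl2, −78 to 0 °C; 7, −78 to 0 °C; then pH 7 buffer, MeOH, H2O2, 0 °C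
Reagents that add atoms: none
Why: Evans syn-aldol reaction of a glycolate-type imide: the boron Z-enolate reacts through a chair transition state on the face opposite the benzyl group, so the (R)-auxiliary sets C8'' and C7'' together as the (2R,3S) syn adduct, which is the threo (7''S,8''S) unit.

Step 4
Reactants: 10 the syn-aldol imide
Product: 11 (1S,2S)-1-[4-(benzyloxy)-3-methoxyphenyl]-2-(4-bromo-2-methoxyphenoxy)propane-1,3-diol
Conditions: NaBH4, THF/H2O, 0 °C to rt
Reagents that add atoms: none
Why: Borohydride reduction of the activated exocyclic imide carbonyl to the primary alcohol with release of the auxiliary; neither stereocentre is enolisable afterwards.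

Step 5
Reactants: 11 the 1,3-diol
Product: 12 (1S,2S)-1-[4-(benzyloxy)-3-methoxyphenyl]-2-(4-bromo-2-methoxyphenoxy)propane-1,3-diol bis(tert-butyldimethylsilyl) ether
Conditions: TBSOTf, 2,6-lutidine, CH2Cl2, 0 °C
Reagents that add atoms: tert-butyldimethylsilyl trifluoromethanesulfonate, CC(C)(C)[Si](C)(C)OS(=O)(=O)C(F)(F)F
Why: Silylation of a primary and a secondary benzylic alcohol with a silyl triflate; the silyl ethers tolerate organolithium, light, aluminium hydride, chromate and amide base.

Step 6
Reactants: 12 the aryl bromide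
Product: 14 Ar*–CHO, 3-methoxy-4-{[(1S,2S)-1-[4-(benzyloxy)-3-methoxyphenyl]-1,3-bis[(tert-butyldimethylsilyl)oxy]propan-2-yl]oxy}benzaldehyde, via aryllithium 13 (not isolated)
Conditions: n-BuLi, THF, −78 °C; DMF, −78 to 0 °C; NH4Cl (aq)
Reagents that add atoms: N,N-dimethylformamide, CN(C)C=O
Why: Bromine–lithium exchange is faster than any deprotonation at −78 °C, and formylation of the aryllithium gives the vanillin-type aldehyde.

Step 7
Reactants: 14 Ar*–CHO; 15 furan
Product: 16 (1R,5S,6R)-6-Ar*-2,7-dioxabicyclo[3.2.0]hept-3-ene (exo adduct); 17 (1S,5R,6S)-6-Ar*-2,7-dioxabicyclo[3.2.0]hept-3-ene (exo adduct from the other furan face)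
Conditions: hν (medium-pressure Hg lamp, Pyrex, λ > 300 nm), furan (large excess)/benzene, 5 °C, argon
Reagents that add atoms: none
Why: Paternò–Büchi [2+2] photocycloaddition of an aryl aldehyde to furan (the photo-aldol reaction), a known reaction type for this substrate pair. The excited triplet aldehyde bonds through oxygen to a furan α-carbon (the C9'–O7' bond), giving a triplet 1,4-biradical whose ring radical is allylic and oxygen-stabilised and whose other terminus is benzylic. After intersystem crossing the two radical termini combine at the furan β-carbon (the C7'–C8' bond), which closes the four-membered oxetane; the five-membered ring is not formed but survives as a 2,3-dihydrofuran. The ring fusion (C1, C5) is necessarily cis, and the aryl group at C6 takes the exo position on the convex face because the biradical closes from the conformer that turns the aryl group away from the ring. This exo geometry is the anti C7'–O/C8' relation of the target. Regioselectivity is needed and is secured by formation of the more stabilised biradical. Chemoselectivity is secured because only the aldehyde absorbs above 300 nm and excess furan outcompetes hydrogen abstraction and a second addition to the product enol ether. The two faces of furan are not differentiated by the remote side-chain centres, so 16 and 17 should form in about equal amounts and are taken on together.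

Step 8
Reactants: 16 (1R,5S,6R)-6-Ar*-2,7-dioxabicyclo[3.2.0]hept-3-ene; 17 (1S,5R,6S)-6-Ar*-2,7-dioxabicyclo[3.2.0]hept-3-ene
Product: 18 (R)-Ar*[(3R)-2,3-dihydrofuran-3-yl]methanol; 19 (S)-Ar*[(3S)-2,3-dihydrofuran-3-yl]methanol
Conditions: iBu2AlH, toluene, −78 to −20 °C; then aqueous Rochelle salt (KNaC4H4O6)
Reagents that add atoms: none
Why: Reductive cleavage of an acetal C–O bond by a Lewis acidic aluminium hydride, a reaction type known for cyclic and bicyclic acetals, of which the 2-alkoxyoxetane is a strained member: aluminium binds the more basic oxetane oxygen, the C9'–O7' bond ionises with help from the ring oxygen, and hydride is delivered within the ion pair. C9' becomes a methylene group and C8' and C7' are untouched, so 16 gives 18 and 17 gives 19 (the descriptor of C8' changes only through the priority change).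

Step 9
Reactants: 18 (R)-Ar*[(3R)-2,3-dihydrofuran-3-yl]methanol; 19 (S)-Ar*[(3S)-2,3-dihydrofuran-3-yl]methanol
Product: 20 tert-butyl{(R)-Ar*[(3R)-2,3-dihydrofuran-3-yl]methoxy}dimethylsilane
Conditions: (S)-benzotetramisole [(S)-2-phenyl-2,3-dihydroimidazo[2,1-b][1,3]benzothiazole] (5 mol%), (iPrCO)2O (0.55 equiv based on 18 plus 19), iPr2NEt, Na2SO4, CHCl3, 0 °C; then 2,6-lutidine, TBSOTf (excess), −40 to 0 °C; chromatography
Reagents that add atoms: tert-butyldimethylsilyl trifluoromethanesulfonate, CC(C)(C)[Si](C)(C)OS(=O)(=O)C(F)(F)F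
Why: Acyl-transfer kinetic resolution of a secondary benzylic alcohol by a chiral isothiourea, applied to the isomer pair: the catalyst reads only the carbinol centre (aryl against branched alkyl) and converts the (S)-carbinol 19 into its isobutyrate with the limiting anhydride, while 18 stays free. The silyl triflate then silylates the remaining hindered alcohol in the same flask under amine buffering that spares the enol ether, so 20 is parted from the ester of 19 by polarity and O7' is protected against the oxidation and the base that follow.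

Step 10
Reactants: 20 the silylated dihydrofuran
Product: 21 (4R)-4-{(R)-Ar*[(tert-butyldimethylsilyl)oxy]methyl}dihydrofuran-2(3H)-one
Conditions: pyridinium chlorochromate (C5H5NH[CrO3Cl]), NaOAc, 4 Å molecular sieves, CH2Cl2, rt
Reagents that add atoms: pyridinium chlorochromate, [O-][Cr](=O)(=O)Cl.c1cc[nH+]cc1
Why: Chlorochromate oxidation of a cyclic enol ether to the lactone, a known conversion of 2,3-dihydrofurans and glycals; the carbonyl appears at the oxygen-bearing enol ether carbon (C9) and no stereocentre is involved.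

Step 11
Reactants: 22 4-(benzyloxy)-3-methoxybenzyl alcohol
Product: 23 4-(benzyloxy)-3-methoxybenzyl bromide
Conditions: PBr3, Et2O, 0 °C
Reagents that add atoms: phosphorus tribromide, BrP(Br)Br
Why: Standard conversion of a benzylic alcohol into the bromide; the product is used directly.

Step 12
Reactants: 21 the β-substituted lactone; 23 4-(benzyloxy)-3-methoxybenzyl bromide
Product: 25 (3R,4R)-3-[4-(benzyloxy)-3-methoxybenzyl]-4-{(R)-Ar*[(tert-butyldimethylsilyl)oxy]methyl}dihydrofuran-2(3H)-one, via lithium enolate 24 (not isolated)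
Conditions: LiN(SiMe3)2, THF, −78 °C; then 23, DMPU, −78 to −40 °C
Reagents that add atoms: none
Why: Alkylation of a γ-butyrolactone lithium enolate, the standard entry to trans-dibenzylbutyrolactone lignans: the bromide approaches anti to the bulky C8' substituent, which sets C8 as R (trans).

Step 13
Reactants: 25 the tris(silyl ether)
Product: 26 (3R,4R)-3-[4-(benzyloxy)-3-methoxybenzyl]-4-[(R)-hydroxy(3-methoxy-4-{[(1S,2S)-1-[4-(benzyloxy)-3-methoxyphenyl]-1,3-dihydroxypropan-2-yl]oxy}phenyl)methyl]dihydrofuran-2(3H)-one
Conditions: HF·pyridine, pyridine, THF, 0 °C to rt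
Reagents that add atoms: none
Why: Buffered fluoride desilylation removes the three silyl ethers without base (no translactonisation, no epimerisation at C8) and, with the phenols still benzylated, without a quinone methide pathway.

Step 14
Reactants: 26 the bis(benzyl ether) triol
Product: 27 (3R,4R)-4-[(R)-hydroxy(3-methoxy-4-{[(1S,2S)-1,3-dihydroxy-1-(4-hydroxy-3-methoxyphenyl)propan-2-yl]oxy}phenyl)methyl]-3-(4-hydroxy-3-methoxybenzyl)dihydrofuran-2(3H)-one (target)
Conditions: H2 (1 atm), Pd/C (10% palladium on carbon), EtOAc, rt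
Reagents that add atoms: none
Why: Neutral hydrogenolysis of aryl benzyl ethers is much faster than cleavage of benzylic alcohols in the absence of acid; no stereocentre is touched.

## Compound list

1 | 4-bromo-2-methoxyphenol | COc1cc(Br)ccc1O | starting material
2 | bromoacetic acid | OC(=O)CBr | starting material
3 | (4-bromo-2-methoxyphenoxy)acetic acid | COc1cc(Br)ccc1OCC(O)=O | intermediate
4 | (R)-4-benzyloxazolidin-2-one | O=C1N[C@H](Cc2ccccc2)CO1 | starting material
5 | (4-bromo-2-methoxyphenoxy)acetic pivalic anhydride (not isolated) | COc1cc(Br)ccc1OCC(=O)OC(=O)C(C)(C)C | intermediate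
6 | (R)-4-benzyl-3-[(4-bromo-2-methoxyphenoxy)acetyl]oxazolidin-2-one | COc1cc(Br)ccc1OCC(=O)N1[C@H](Cc2ccccc2)COC1=O | intermediate
7 | 4-(benzyloxy)-3-methoxybenzaldehyde | COc1cc(C=O)ccc1OCc1ccccc1 | starting material
8 | dibutylboron (Z)-enolate of 6 (not isolated) | COc1cc(Br)ccc1O/C=C(\OB(CCCC)CCCC)N1[C@H](Cc2ccccc2)COC1=O | intermediate
9 | dibutylboron aldolate of 10 (not isolated) | COc1cc(Br)ccc1O[C@@H](C(=O)N1[C@H](Cc2ccccc2)COC1=O)[C@@H](OB(CCCC)CCCC)c1ccc(OCc2ccccc2)c(OC)c1 | intermediate
10 | (R)-4-benzyl-3-[(2R,3S)-3-[4-(benzyloxy)-3-methoxyphenyl]-2-(4-bromo-2-methoxyphenoxy)-3-hydroxypropanoyl]oxazolidin-2-one | COc1cc(Br)ccc1O[C@@H](C(=O)N1[C@H](Cc2ccccc2)COC1=O)[C@@H](O)c1ccc(OCc2ccccc2)c(OC)c1 | intermediate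
11 | (1S,2S)-1-[4-(benzyloxy)-3-methoxyphenyl]-2-(4-bromo-2-methoxyphenoxy)propane-1,3-diol | COc1cc(Br)ccc1O[C@@H](CO)[C@@H](O)c1ccc(OCc2ccccc2)c(OC)c1 | intermediate
12 | bis(tert-butyldimethylsilyl) ether of 11 | COc1cc(Br)ccc1O[C@@H](CO[Si](C)(C)C(C)(C)C)[C@@H](O[Si](C)(C)C(C)(C)C)c1ccc(OCc2ccccc2)c(OC)c1 | intermediate
13 | aryllithium from 12, Ar*–Li (not isolated) | COc1cc([Li])ccc1O[C@@H](CO[Si](C)(C)C(C)(C)C)[C@@H](O[Si](C)(C)C(C)(C)C)c1ccc(OCc2ccccc2)c(OC)c1 | intermediate
14 | 3-methoxy-4-{[(1S,2S)-1-[4-(benzyloxy)-3-methoxyphenyl]-1,3-bis[(tert-butyldimethylsilyl)oxy]propan-2-yl]oxy}benzaldehyde, Ar*–CHO | COc1cc(C=O)ccc1O[C@@H](CO[Si](C)(C)C(C)(C)C)[C@@H](O[Si](C)(C)C(C)(C)C)c1ccc(OCc2ccccc2)c(OC)c1 | intermediate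
15 | furan | c1ccoc1 | starting material
16 | (1R,5S,6R)-6-Ar*-2,7-dioxabicyclo[3.2.0]hept-3-ene (exo) | C1=CO[C@H]2[C@@H]1[C@@H](O2)c1ccc(O[C@@H](CO[Si](C)(C)C(C)(C)C)[C@@H](O[Si](C)(C)C(C)(C)C)c2ccc(OCc3ccccc3)c(OC)c2)c(OC)c1 | intermediate
17 | (1S,5R,6S)-6-Ar*-2,7-dioxabicyclo[3.2.0]hept-3-ene (exo, unwanted isomer) | C1=CO[C@@H]2[C@H]1[C@H](O2)c1ccc(O[C@@H](CO[Si](C)(C)C(C)(C)C)[C@@H](O[Si](C)(C)C(C)(C)C)c2ccc(OCc3ccccc3)c(OC)c2)c(OC)c1 | intermediate
18 | (R)-Ar*[(3R)-2,3-dihydrofuran-3-yl]methanol | C1=COC[C@@H]1[C@@H](O)c1ccc(O[C@@H](CO[Si](C)(C)C(C)(C)C)[C@@H](O[Si](C)(C)C(C)(C)C)c2ccc(OCc3ccccc3)c(OC)c2)c(OC)c1 | intermediate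
19 | (S)-Ar*[(3S)-2,3-dihydrofuran-3-yl]methanol (unwanted isomer) | C1=COC[C@H]1[C@H](O)c1ccc(O[C@@H](CO[Si](C)(C)C(C)(C)C)[C@@H](O[Si](C)(C)C(C)(C)C)c2ccc(OCc3ccccc3)c(OC)c2)c(OC)c1 | intermediate
20 | tert-butyl{(R)-Ar*[(3R)-2,3-dihydrofuran-3-yl]methoxy}dimethylsilane | C1=COC[C@@H]1[C@@H](O[Si](C)(C)C(C)(C)C)c1ccc(O[C@@H](CO[Si](C)(C)C(C)(C)C)[C@@H](O[Si](C)(C)C(C)(C)C)c2ccc(OCc3ccccc3)c(OC)c2)c(OC)c1 | intermediate
21 | (4R)-4-{(R)-Ar*[(tert-butyldimethylsilyl)oxy]methyl}dihydrofuran-2(3H)-one | O=C1C[C@H](CO1)[C@@H](O[Si](C)(C)C(C)(C)C)c1ccc(O[C@@H](CO[Si](C)(C)C(C)(C)C)[C@@H](O[Si](C)(C)C(C)(C)C)c2ccc(OCc3ccccc3)c(OC)c2)c(OC)c1 | intermediate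
22 | 4-(benzyloxy)-3-methoxybenzyl alcohol | COc1cc(CO)ccc1OCc1ccccc1 | starting material
23 | 4-(benzyloxy)-3-methoxybenzyl bromide | COc1cc(CBr)ccc1OCc1ccccc1 | intermediate
24 | lithium enolate of 21 (not isolated) | [Li]OC1=C[C@H](CO1)[C@@H](O[Si](C)(C)C(C)(C)C)c1ccc(O[C@@H](CO[Si](C)(C)C(C)(C)C)[C@@H](O[Si](C)(C)C(C)(C)C)c2ccc(OCc3ccccc3)c(OC)c2)c(OC)c1 | intermediate
25 | (3R,4R)-3-[4-(benzyloxy)-3-methoxybenzyl]-4-{(R)-Ar*[(tert-butyldimethylsilyl)oxy]methyl}dihydrofuran-2(3H)-one | COc1cc(C[C@H]2C(=O)OC[C@@H]2[C@@H](O[Si](C)(C)C(C)(C)C)c2ccc(O[C@@H](CO[Si](C)(C)C(C)(C)C)[C@@H](O[Si](C)(C)C(C)(C)C)c3ccc(OCc4ccccc4)c(OC)c3)c(OC)c2)ccc1OCc1ccccc1 | intermediate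
26 | (3R,4R)-3-[4-(benzyloxy)-3-methoxybenzyl]-4-[(R)-hydroxy(3-methoxy-4-{[(1S,2S)-1-[4-(benzyloxy)-3-methoxyphenyl]-1,3-dihydroxypropan-2-yl]oxy}phenyl)methyl]dihydrofuran-2(3H)-one | COc1cc(C[C@H]2C(=O)OC[C@@H]2[C@@H](O)c2ccc(O[C@@H](CO)[C@@H](O)c3ccc(OCc4ccccc4)c(OC)c3)c(OC)c2)ccc1OCc1ccccc1 | intermediate
27 | (3R,4R)-4-[(R)-hydroxy(3-methoxy-4-{[(1S,2S)-1,3-dihydroxy-1-(4-hydroxy-3-methoxyphenyl)propan-2-yl]oxy}phenyl)methyl]-3-(4-hydroxy-3-methoxybenzyl)dihydrofuran-2(3H)-one | COc1cc(C[C@H]2C(=O)OC[C@@H]2[C@@H](O)c2ccc(O[C@@H](CO)[C@@H](O)c3ccc(O)c(OC)c3)c(OC)c2)ccc1O | target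

## Step count and least certain steps

Total: 14 steps. Longest linear sequence: 13 steps (steps 1–10 and 12–14, from 1 to 27); step 11 is a one-step branch.

**Step 7 (key step).** The 3,4-dialkoxybenzaldehyde triplet has considerable π,π* character, so addition to furan may be slow. Hydrogen abstraction, pinacol coupling, a second addition to the enol ether of the product and loss of exo selectivity could then compete. Half of 14 also enters the unwanted series by design. The fallback replaces the photocycloaddition by a ground-state, auxiliary-controlled anti-aldol reaction; it sets out from 14 (with 4 as source of the second component) and returns at 21. Oxazolidinone 4 is acylated with pent-4-enoyl chloride to (R)-4-benzyl-3-(pent-4-enoyl)oxazolidin-2-one F1. Its MgCl2-catalysed anti-aldol addition to 14 (Et3N, Me3SiCl, EtOAc) gives the O-trimethylsilyl anti-aldol adduct F2 through the chelated enolate, which is attacked on the face opposite to that of the boron enolate. Methanolysis gives the free anti-aldol F3, TBSOTf its silyl ether F4, and LiBH4 the primary alcohol F5 (C9'). Lemieux–Johnson cleavage of the allyl group (OsO4, NaIO4) gives lactol F6, which is oxidised (TEMPO, PhI(OAc)2) to 21. This sequence fixes C7' and C8' absolutely and discards nothing, but it is longer.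

**Step 8.** After ionisation of the acetal, the furanium-type oxocarbenium ion may lose the C8' proton faster than it accepts hydride. That aromatises the ring to a 3-furyl carbinol and destroys C8'. The fallback removes the enol ether before the acetal is opened; it sets out from 16 (in its mixture with 17) and returns at 21. Hydrogenation (H2, Rh/Al2O3, EtOAc) gives (1R,5S,6R)-6-Ar*-2,7-dioxabicyclo[3.2.0]heptane F7 and its isomer (1S,5R,6S)-6-Ar*-2,7-dioxabicyclo[3.2.0]heptane F8. Methanolysis (pyridinium p-toluenesulfonate, MeOH, 0 °C), now without an aromatisation path, gives (R)-Ar*[(3S)-2-methoxytetrahydrofuran-3-yl]methanol F9 and (S)-Ar*[(3R)-2-methoxytetrahydrofuran-3-yl]methanol F10, each as an anomer mixture. The acylation of step 9 converts F10 into the isobutyrate of F10 F11 and leaves F9, which TBSOTf converts into the silyl ether of F9 F12. Mild hydrolysis of the methyl acetal and NaBH4 reduction give (2R)-2-{(R)-Ar*[(tert-butyldimethylsilyl)oxy]methyl}butane-1,4-diol F13. Oxidative lactonisation (TEMPO, PhI(OAc)2) at the less hindered primary alcohol gives 21.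

**Step 9.** The carbinol is flanked by two branched groups and a large para substituent, so discrimination between 18 and 19 in the acyl transfer may be too low. Traces of acid may hydrate the enol ether, and the carboxylate formed in the first stage consumes part of the silyl triflate. The fallback is a covalent separation; it sets out from the mixture of 18 and 19 and returns at 20. Esterification with (S)-2-methoxy-2-phenylacetic acid (DCC, DMAP) gives the (S)-2-methoxy-2-phenylacetate of 18 F14 and the (S)-2-methoxy-2-phenylacetate of 19 F15. These esters differ at centres next to the new stereocentre and are separated by chromatography. K2CO3 in MeOH releases 18 from F14, and TBSOTf with 2,6-lutidine then gives 20.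

**Step 14.** Over-reduction by hydrogenolysis of the para-oxygenated benzylic C–O bonds at C7' and C7'' may accompany debenzylation. The fallback reverses the order of unmasking; it sets out from 25 and returns at 27. Hydrogenolysis of 25 (H2, Pd/C), while both benzylic oxygens are still silylated, gives the bis-phenol tris(silyl ether) F16. Desilylation with fluoride buffered by acetic acid (Bu4NF, AcOH) then gives 27.

## Further compounds

F1 | step 7 | (R)-4-benzyl-3-(pent-4-enoyl)oxazolidin-2-one | C=CCCC(=O)N1[C@H](Cc2ccccc2)COC1=O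
F2 | step 7 | (R)-4-benzyl-3-[(2S)-2-{(R)-Ar*[(trimethylsilyl)oxy]methyl}pent-4-enoyl]oxazolidin-2-one | O=C(N1[C@H](Cc2ccccc2)COC1=O)[C@@H](CC=C)[C@@H](O[Si](C)(C)C)c1ccc(O[C@@H](CO[Si](C)(C)C(C)(C)C)[C@@H](O[Si](C)(C)C(C)(C)C)c2ccc(OCc3ccccc3)c(OC)c2)c(OC)c1
F3 | step 7 | (R)-4-benzyl-3-[(2S)-2-{(R)-Ar*(hydroxy)methyl}pent-4-enoyl]oxazolidin-2-one | O=C(N1[C@H](Cc2ccccc2)COC1=O)[C@@H](CC=C)[C@@H](O)c1ccc(O[C@@H](CO[Si](C)(C)C(C)(C)C)[C@@H](O[Si](C)(C)C(C)(C)C)c2ccc(OCc3ccccc3)c(OC)c2)c(OC)c1
F4 | step 7 | (R)-4-benzyl-3-[(2S)-2-{(R)-Ar*[(tert-butyldimethylsilyl)oxy]methyl}pent-4-enoyl]oxazolidin-2-one | O=C(N1[C@H](Cc2ccccc2)COC1=O)[C@@H](CC=C)[C@@H](O[Si](C)(C)C(C)(C)C)c1ccc(O[C@@H](CO[Si](C)(C)C(C)(C)C)[C@@H](O[Si](C)(C)C(C)(C)C)c2ccc(OCc3ccccc3)c(OC)c2)c(OC)c1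
F5 | step 7 | (2R)-2-{(R)-Ar*[(tert-butyldimethylsilyl)oxy]methyl}pent-4-en-1-ol | OC[C@@H](CC=C)[C@@H](O[Si](C)(C)C(C)(C)C)c1ccc(O[C@@H](CO[Si](C)(C)C(C)(C)C)[C@@H](O[Si](C)(C)C(C)(C)C)c2ccc(OCc3ccccc3)c(OC)c2)c(OC)c1
F6 | step 7 | (4R)-4-{(R)-Ar*[(tert-butyldimethylsilyl)oxy]methyl}tetrahydrofuran-2-ol (anomer mixture) | OC1C[C@H](CO1)[C@@H](O[Si](C)(C)C(C)(C)C)c1ccc(O[C@@H](CO[Si](C)(C)C(C)(C)C)[C@@H](O[Si](C)(C)C(C)(C)C)c2ccc(OCc3ccccc3)c(OC)c2)c(OC)c1
F7 | step 8 | (1R,5S,6R)-6-Ar*-2,7-dioxabicyclo[3.2.0]heptane | C1CO[C@H]2[C@@H]1[C@@H](O2)c1ccc(O[C@@H](CO[Si](C)(C)C(C)(C)C)[C@@H](O[Si](C)(C)C(C)(C)C)c2ccc(OCc3ccccc3)c(OC)c2)c(OC)c1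
F8 | step 8 | (1S,5R,6S)-6-Ar*-2,7-dioxabicyclo[3.2.0]heptane | C1CO[C@@H]2[C@H]1[C@H](O2)c1ccc(O[C@@H](CO[Si](C)(C)C(C)(C)C)[C@@H](O[Si](C)(C)C(C)(C)C)c2ccc(OCc3ccccc3)c(OC)c2)c(OC)c1
F9 | step 8 | (R)-Ar*[(3S)-2-methoxytetrahydrofuran-3-yl]methanol (anomer mixture) | C1COC(OC)[C@@H]1[C@@H](O)c1ccc(O[C@@H](CO[Si](C)(C)C(C)(C)C)[C@@H](O[Si](C)(C)C(C)(C)C)c2ccc(OCc3ccccc3)c(OC)c2)c(OC)c1
F10 | step 8 | (S)-Ar*[(3R)-2-methoxytetrahydrofuran-3-yl]methanol (anomer mixture) | C1COC(OC)[C@H]1[C@H](O)c1ccc(O[C@@H](CO[Si](C)(C)C(C)(C)C)[C@@H](O[Si](C)(C)C(C)(C)C)c2ccc(OCc3ccccc3)c(OC)c2)c(OC)c1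
F11 | step 8 | isobutyrate of F10 | C1COC(OC)[C@H]1[C@H](OC(=O)C(C)C)c1ccc(O[C@@H](CO[Si](C)(C)C(C)(C)C)[C@@H](O[Si](C)(C)C(C)(C)C)c2ccc(OCc3ccccc3)c(OC)c2)c(OC)c1
F12 | step 8 | tert-butyldimethylsilyl ether of F9 | C1COC(OC)[C@@H]1[C@@H](O[Si](C)(C)C(C)(C)C)c1ccc(O[C@@H](CO[Si](C)(C)C(C)(C)C)[C@@H](O[Si](C)(C)C(C)(C)C)c2ccc(OCc3ccccc3)c(OC)c2)c(OC)c1
F13 | step 8 | (2R)-2-{(R)-Ar*[(tert-butyldimethylsilyl)oxy]methyl}butane-1,4-diol | OCC[C@H](CO)[C@@H](O[Si](C)(C)C(C)(C)C)c1ccc(O[C@@H](CO[Si](C)(C)C(C)(C)C)[C@@H](O[Si](C)(C)C(C)(C)C)c2ccc(OCc3ccccc3)c(OC)c2)c(OC)c1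
F14 | step 9 | (S)-2-methoxy-2-phenylacetate of 18 | C1=COC[C@@H]1[C@@H](OC(=O)[C@@H](OC)c2ccccc2)c1ccc(O[C@@H](CO[Si](C)(C)C(C)(C)C)[C@@H](O[Si](C)(C)C(C)(C)C)c2ccc(OCc3ccccc3)c(OC)c2)c(OC)c1
F15 | step 9 | (S)-2-methoxy-2-phenylacetate of 19 | C1=COC[C@H]1[C@H](OC(=O)[C@@H](OC)c2ccccc2)c1ccc(O[C@@H](CO[Si](C)(C)C(C)(C)C)[C@@H](O[Si](C)(C)C(C)(C)C)c2ccc(OCc3ccccc3)c(OC)c2)c(OC)c1
F16 | step 14 | (3R,4R)-3-(4-hydroxy-3-methoxybenzyl)-4-{(R)-[(tert-butyldimethylsilyl)oxy](3-methoxy-4-{[(1S,2S)-1,3-bis[(tert-butyldimethylsilyl)oxy]-1-(4-hydroxy-3-methoxyphenyl)propan-2-yl]oxy}phenyl)methyl}dihydrofuran-2(3H)-one | COc1cc(C[C@H]2C(=O)OC[C@@H]2[C@@H](O[Si](C)(C)C(C)(C)C)c2ccc(O[C@@H](CO[Si](C)(C)C(C)(C)C)[C@@H](O[Si](C)(C)C(C)(C)C)c3ccc(O)c(OC)c3)c(OC)c2)ccc1O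
A1 | alternative 1 | (E)-3-[4-(allyloxy)-3-methoxyphenyl]allyl methyl 2-diazomalonate | COC(=O)C(=[N+]=[N-])C(=O)OC/C=C/c1ccc(OCC=C)c(OC)c1
A2 | alternative 1 | methyl 6-exo-[4-(allyloxy)-3-methoxyphenyl]-2-oxo-3-oxabicyclo[3.1.0]hexane-1-carboxylate (C8' as in the target) | COC(=O)[C@@]12C(=O)OC[C@@H]1[C@H]2c1ccc(OCC=C)c(OC)c1
A3 | alternative 2 | 3-{(R)-[4-(benzyloxy)-3-methoxyphenyl][(tert-butyldimethylsilyl)oxy]methyl}cyclobutan-1-one | O=C1CC(C1)[C@@H](O[Si](C)(C)C(C)(C)C)c1ccc(OCc2ccccc2)c(OC)c1
A4 | alternative 2 | (4R)-4-{(R)-[4-(benzyloxy)-3-methoxyphenyl][(tert-butyldimethylsilyl)oxy]methyl}dihydrofuran-2(3H)-one | O=C1C[C@H](CO1)[C@@H](O[Si](C)(C)C(C)(C)C)c1ccc(OCc2ccccc2)c(OC)c1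
A5 | alternative 3 | methyl (2R)-4-[4-(allyloxy)-3-methoxyphenyl]-2-[4-(benzyloxy)-3-methoxybenzyl]-4-oxobutanoate | COC(=O)[C@H](Cc1ccc(OCc2ccccc2)c(OC)c1)CC(=O)c1ccc(OCC=C)c(OC)c1
A6 | alternative 3 | formaldehyde | C=O
A7 | alternative 3 | (3R,4R)-4-[4-(allyloxy)-3-methoxybenzoyl]-3-[4-(benzyloxy)-3-methoxybenzyl]dihydrofuran-2(3H)-one | COc1cc(C[C@H]2C(=O)OC[C@@H]2C(=O)c2ccc(OCC=C)c(OC)c2)ccc1OCc1ccccc1
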